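Each quinone ring (A and A') is numbered C1=O, C2–OH, C3–CH3, C4=O, C5 (inter-ring bond), C6 (arylethyl). The plan rests on cutting C6–CH2 and C6'–CH2. C6 is the only ring carbon carrying a primary alkyl group, and once the chains are removed it is the only C–H of an electron-poor quinone. In one operation, silver-catalysed persulfate decarboxylation of 3-(2-methoxyphenyl)propanoic acid delivers the 2-arylethyl radical to C6 and C6', forming both bonds at the quinone oxidation level. The precursor is the C5–C5'-linked dimer of 2-methoxy-3-methyl-1,4-benzoquinone, its C2 hydroxyls masked as methyl ethers. It is made by homocoupling an aryl bromide while the axis is still lightly hindered.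

Key step: step 5

Assumption: the target string carries no stereodescriptor, so the hindered C5–C5' axis is taken as unspecified and the material is made racemic; there is no stereocentre to set.
Locants: quinone rings use the C1–C6 numbering above; benzenoid intermediates use the locants of their own names.

Step 1
Reactants: 1 1,2,4-trimethoxybenzene
Product: 3 1,2,4-trimethoxy-3-methylbenzene, via 2,3,6-trimethoxyphenyllithium 2 (not isolated)
Conditions: n-BuLi, THF, 0 °C to rt; then MeI, 0 °C to rt
Reagents that add atoms: iodomethane, CI
Why: Directed ortho-metalation: C3–H lies between the C2 and C4 methoxy groups, whose combined coordination and inductive acidification should steer n-BuLi to that carbon, and the aryllithium is then methylated by SN2 attack on MeI.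

Step 2
Reactants: 3 1,2,4-trimethoxy-3-methylbenzene
Product: 4 1-bromo-2,4,5-trimethoxy-3-methylbenzene
Conditions: NBS, MeCN, 0 °C to rt, dark
Reagents that add atoms: N-bromosuccinimide, O=C1CCC(=O)N1Br
Why: Electrophilic aromatic bromination: C5 of 3 is para to the C2 methoxy and ortho to the C4 methoxy group, whereas C6 is activated by only one methoxy group and the methyl group, so polar bromination should enter at C5 and leave the benzylic methyl untouched.

Step 3
Reactants: 4 1-bromo-2,4,5-trimethoxy-3-methylbenzene (two molecules)
Product: 6 2,2',4,4',5,5'-hexamethoxy-3,3'-dimethyl-1,1'-biphenyl, via aryl pinacol boronate 5 (not isolated)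
Conditions: B2pin2 (0.55 equiv), Pd(dppf)Cl2 (5 mol %), K2CO3, DMSO, 80 °C
Reagents that add atoms: none
Why: One-pot Miyaura borylation/Suzuki–Miyaura coupling: with half an equivalent of B2pin2 and a carbonate base, the boronate 5 formed from part of 4 should cross-couple at once with the remaining 4, and the new bond is flanked by only two ortho methoxy groups, well within the scope of this coupling.

Step 4
Reactants: 6 2,2',4,4',5,5'-hexamethoxy-3,3'-dimethyl-1,1'-biphenyl
Product: 7 4,4'-dimethoxy-5,5'-dimethyl-[1,1'-bi(cyclohexa-1,4-diene)]-3,3',6,6'-tetrone (the C5–C5' dimer of 2-methoxy-3-methyl-1,4-benzoquinone)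
Conditions: (NH4)2Ce(NO3)6 (5–6 equiv), MeCN–H2O, 0 °C, dark; used promptly
Reagents that add atoms: water, O
Why: Oxidative demethylation by tetravalent cerium: in each ring the para-related methoxy groups at biphenyl C2 and C5 should be lost through the arene radical cation and attack of water to give the para-quinone, while the C4 methoxy group stays as a vinylogous ester and biphenyl C6–H becomes quinone C6–H.

Step 5
Reactants: 7 4,4'-dimethoxy-5,5'-dimethyl-[1,1'-bi(cyclohexa-1,4-diene)]-3,3',6,6'-tetrone; 8 3-(2-methoxyphenyl)propanoic acid (excess)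
Product: 10 4,4'-dimethoxy-5,5'-dimethyl-2,2'-bis[2-(2-methoxyphenyl)ethyl]-[1,1'-bi(cyclohexa-1,4-diene)]-3,3',6,6'-tetrone, via mono-alkylated biquinone 9 (not isolated)
Conditions: AgNO3 (0.3 equiv), (NH4)2S2O8 (5 equiv, slow addition as aqueous solution), 8 (5 equiv), MeCN–H2O, 65 °C, dark
Reagents that add atoms: none
Why: Persulfate raises monovalent silver to divalent silver, which removes one electron from the carboxylate of 8, and loss of CO2 leaves the primary, nucleophilic 2-(2-methoxyphenyl)ethyl radical (its 1,2-aryl shift is degenerate and therefore harmless). The radical adds to C6–H of ring A of 7, which the quinonyl group at C5 makes still more electron-poor, the adduct radical is spread over C5, the C4 carbonyl oxygen and ring A', and a second one-electron oxidation with loss of the C6 proton restores the quinone as 9; the same events on ring A' give 10. The closest known reaction type is the Jacobsen–Torssell (Minisci-type) silver/persulfate decarboxylative alkylation of benzo- and naphthoquinones with primary carboxylic acids, applied here twice in one flask. No ring is closed and no stereocentre is made; the C5–C5' axis merely becomes more hindered and is obtained racemic. The selectivity required is attack at C–H rather than at a substituted quinone carbon, and the substrate secures it because C6 and C6' are the only hydrogen-bearing quinone carbons, so neither regioisomers nor over-alkylation can arise. Excess 8 and slow addition of the oxidant should carry 9 through to 10 and keep silver-mediated decarboxylation ahead of oxidation of the anisole ring, while any methoxyquinone hydrolysed by the acidic medium still converges on 12 in step 6.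

Step 6
Reactants: 10 4,4'-dimethoxy-5,5'-dimethyl-2,2'-bis[2-(2-methoxyphenyl)ethyl]-[1,1'-bi(cyclohexa-1,4-diene)]-3,3',6,6'-tetrone
Product: 12 4,4'-dihydroxy-5,5'-dimethyl-2,2'-bis[2-(2-methoxyphenyl)ethyl]-[1,1'-bi(cyclohexa-1,4-diene)]-3,3',6,6'-tetrone (target), via disodium bis(quinonolate) 11 (not isolated)
Conditions: 2 M aq NaOH, MeOH, N2, rt; then 1 M aq HCl
Reagents that add atoms: sodium hydroxide, [Na+].[OH-]
Why: Addition–elimination (saponification of a vinylogous ester): hydroxide should attack C2 of each fully substituted quinone and expel methoxide, the quinonolate 11 is shielded from further attack by its charge, the two anisole ethers are inert to aqueous base, and acid liberates 12.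

Compound list
1 | 1,2,4-trimethoxybenzene | COc1ccc(OC)c(OC)c1 | starting material
2 | 2,3,6-trimethoxyphenyllithium | [Li]c1c(OC)ccc(OC)c1OC | intermediate
3 | 1,2,4-trimethoxy-3-methylbenzene | Cc1c(OC)ccc(OC)c1OC | intermediate
4 | 1-bromo-2,4,5-trimethoxy-3-methylbenzene | COc1cc(Br)c(OC)c(C)c1OC | intermediate
5 | 2-(2,4,5-trimethoxy-3-methylphenyl)-4,4,5,5-tetramethyl-1,3,2-dioxaborolane | COc1cc(B2OC(C)(C)C(C)(C)O2)c(OC)c(C)c1OC | intermediate
6 | 2,2',4,4',5,5'-hexamethoxy-3,3'-dimethyl-1,1'-biphenyl | COc1cc(-c2cc(OC)c(OC)c(C)c2OC)c(OC)c(C)c1OC | intermediate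
7 | 4,4'-dimethoxy-5,5'-dimethyl-[1,1'-bi(cyclohexa-1,4-diene)]-3,3',6,6'-tetrone | COC1=C(C)C(=O)C(C2=CC(=O)C(OC)=C(C)C2=O)=CC1=O | intermediate
8 | 3-(2-methoxyphenyl)propanoic acid | COc1ccccc1CCC(=O)O | starting material
9 | 4,4'-dimethoxy-5,5'-dimethyl-2-[2-(2-methoxyphenyl)ethyl]-[1,1'-bi(cyclohexa-1,4-diene)]-3,3',6,6'-tetrone | COc1ccccc1CCC1=C(C2=CC(=O)C(OC)=C(C)C2=O)C(=O)C(C)=C(OC)C1=O | intermediate
10 | 4,4'-dimethoxy-5,5'-dimethyl-2,2'-bis[2-(2-methoxyphenyl)ethyl]-[1,1'-bi(cyclohexa-1,4-diene)]-3,3',6,6'-tetrone | COc1ccccc1CCC1=C(C2=C(CCc3ccccc3OC)C(=O)C(OC)=C(C)C2=O)C(=O)C(C)=C(OC)C1=O | intermediate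
11 | disodium salt of 12 (both C2 oxygens deprotonated) | COc1ccccc1CCC1=C(C2=C(CCc3ccccc3OC)C(=O)C([O-])=C(C)C2=O)C(=O)C(C)=C([O-])C1=O.[Na+].[Na+] | intermediate
12 | 4,4'-dihydroxy-5,5'-dimethyl-2,2'-bis[2-(2-methoxyphenyl)ethyl]-[1,1'-bi(cyclohexa-1,4-diene)]-3,3',6,6'-tetrone | COc1ccccc1CCC1=C(C2=C(CCc3ccccc3OC)C(=O)C(O)=C(C)C2=O)C(=O)C(C)=C(O)C1=O | target

Total step count: 6. Longest linear sequence: 6 steps (1 to 12); acid 8 is purchased and enters at step 5.

Steps most likely to fail

**1. Step 5.**
- What may go wrong:
  - The second alkylation may stall for steric reasons.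
  - The sulfate radical anion may oxidise the anisole ring of 8 faster than silver decarboxylates the acid.
  - The hot acidic medium may trigger cyclisation of the biquinone, by attack of a carbonyl oxygen on the neighbouring ring.
- Fallback, from 6 back to 10: both chains are installed by polar and palladium chemistry at the arene level, before any quinone exists. NBS (two equivalents, MeCN) should brominate the only remaining ring C–H positions of 6 to give 6,6'-dibromo-2,2',4,4',5,5'-hexamethoxy-3,3'-dimethyl-1,1'-biphenyl F1. Hydroboration of commercial 2-methoxystyrene with 9-BBN-H gives B-[2-(2-methoxyphenyl)ethyl]-9-borabicyclo[3.3.1]nonane F2. A twofold B-alkyl Suzuki–Miyaura coupling of F1 with F2 (Pd(OAc)2, SPhos, K3PO4, THF–H2O, 65 °C) should give 2,2',4,4',5,5'-hexamethoxy-3,3'-dimethyl-6,6'-bis[2-(2-methoxyphenyl)ethyl]-1,1'-biphenyl F3. Oxidation of F3 with (NH4)2Ce(NO3)6 as in step 4 should spare the less electron-rich anisole rings and rejoins the route at 10.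

**2. Step 3.**
- What may go wrong:
  - Hydrodebromination and protodeborylation of the electron-rich partners.
  - A mismatch between the rates of borylation and coupling, which leaves boronate unconsumed.
- Fallback, from 3 back to 6: a metal-free C–H/C–H oxidative dehydrodimerisation. PhI(OCOCF3)2 and BF3·OEt2 in CH2Cl2 at low temperature should oxidise 3 to its radical cation. A second molecule of 3 attacks it through C5, the carbon para to the C2 methoxy group, as is known for 1,2,4-trialkoxybenzenes. Loss of a second electron and two protons gives 6 directly. This bypasses 4 and 5 and makes no compound that the list lacks (F0).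

**3. Step 6.**
- What may go wrong:
  - Base-induced tautomerisation of the alkylquinone to a quinone methide, through loss of a C6–CH2 proton, before hydrolysis is complete.
  - Aerial degradation of the electron-rich dianion.
- Fallback, from 10 back to 12: the O–CH3 bond is cleaved under Lewis-acidic conditions, in place of the C2–O bond under basic ones. BCl3 in CH2Cl2 (−78 to 0 °C) should chelate between the C1 carbonyl and the C2 methoxy oxygen of each ring. Chloride then removes the methyl group by SN2 attack to give the bis(dichloroboryl) ether of the target F4. The anisole ethers lack a chelating neighbour and should persist at this temperature. Aqueous work-up of F4 rejoins the route at 12.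

Further compounds
F1 | step 5 | 6,6'-dibromo-2,2',4,4',5,5'-hexamethoxy-3,3'-dimethyl-1,1'-biphenyl | COc1c(Br)c(-c2c(Br)c(OC)c(OC)c(C)c2OC)c(OC)c(C)c1OC
F2 | step 5 | B-[2-(2-methoxyphenyl)ethyl]-9-borabicyclo[3.3.1]nonane | COc1ccccc1CCB1C2CCCC1CCC2
F3 | step 5 | 2,2',4,4',5,5'-hexamethoxy-3,3'-dimethyl-6,6'-bis[2-(2-methoxyphenyl)ethyl]-1,1'-biphenyl | COc1ccccc1CCc1c(OC)c(OC)c(C)c(OC)c1-c1c(CCc2ccccc2OC)c(OC)c(OC)c(C)c1OC
F0 | step 3 | none | none
F4 | step 6 | bis(dichloroboryl) ether of the target | COc1ccccc1CCC1=C(C2=C(CCc3ccccc3OC)C(=O)C(OB(Cl)Cl)=C(C)C2=O)C(=O)C(C)=C(OB(Cl)Cl)C1=O
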